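**Retrosynthetic overview**
1. Triene last: the C9'=C10' alkene of the side chain by Julia–Kocienski olefination of a PT-sulfone on the finished peroxylactone with (2E,4E)-hepta-2,4-dienal.
2. C3–CH3 bond: SN1 methylation of a bicyclic 3-methoxy-1,2-dioxane through its peroxycarbenium ion (sets C3).
3. 1,2-Dioxane ring (formed second): ozonolysis of a 1,1-disubstituted alkene in MeOH to an α-methoxy hydroperoxide, then peroxy-Michael closure onto the butenolide (sets C7a cis to C4a).
4. Butenolide ring (formed first) with its quaternary C4a: enantioselective dearomative Pd-catalysed γ-allylation of 2-methyl-5-silyloxyfuran, made from 2-methylfuran.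
5. Allyl partner: Cu-catalysed mono-substitution of symmetric 3-chloro-2-(chloromethyl)propene by a C8 chloroalkyl Grignard reagent.

Assumption: the target is read as (3S,4aS,7aS) in furo[3,2-c][1,2]dioxin numbering (C3 = peroxide carbon bearing the chain, C4a/C7a = ring fusion), with the C3 methyl cis to the lactone oxygen; the Trost ligand enantiomer that gives (S)-8 is written as (R,R) and would be exchanged for (S,S) if a test reaction showed the opposite sense.

**Route**

Step 1
Reactants: 1 2-methylfuran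
Product: 3 2-methyl-5-[(trimethylsilyl)oxy]furan, via (5-methylfuran-2-yl)lithium 2 (not isolated)
Conditions: n-BuLi (1.05 equiv), THF, −20 → 0 °C; then Me3SiOOSiMe3 (1.1 equiv), −78 °C → rt; non-aqueous work-up, distillation
Reagents that add atoms: bis(trimethylsilyl) peroxide C[Si](C)(C)OO[Si](C)(C)C
Why: α-lithiation of the furan at C5 followed by electrophilic oxygenation of the heteroaryllithium on the O–O bond of the silyl peroxide gives the silyl ether of the 2-hydroxyfuran, and no stereocentre is formed.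

Step 2
Reactants: 4 1-bromo-8-chlorooctane; 5 3-chloro-2-(chloromethyl)prop-1-ene
Product: 7 11-chloro-2-(chloromethyl)undec-1-ene, via (8-chlorooctyl)magnesium bromide 6 (not isolated)
Conditions: Mg, THF, 40 °C; then added to 5 (3 equiv), Li2CuCl4 (3 mol%), THF, −20 → 0 °C
Reagents that add atoms: none
Why: magnesium inserts into C–Br selectively over C–Cl, and copper-catalysed allylic substitution of the Grignard reagent on the symmetric dichloride gives the same product by SN2 or SN2' attack while excess 5 suppresses double substitution; no stereocentre is formed.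

Step 3
Reactants: 3 2-methyl-5-[(trimethylsilyl)oxy]furan; 7 11-chloro-2-(chloromethyl)undec-1-ene
Product: 8 (5S)-5-(11-chloro-2-methylideneundecyl)-5-methylfuran-2(5H)-one
Conditions: 3 (1.3 equiv), [Pd2(dba)3]·CHCl3 (2.5 mol%), (R,R)-DACH-phenyl Trost ligand (6 mol%), TBAT (1.1 equiv), toluene, 0 °C
Reagents that add atoms: none
Why: Proposed new method: fluoride unmasks the aromatic silyloxyfuran as a soft furan-2-olate that attacks the 2-alkyl-π-allyl palladium cation (both termini CH2, so the electrophile has no regiochemistry) in an outer-sphere fashion through its γ-carbon C5 to give the conjugated butenolide, the chiral pocket of the ligand differentiating the two faces of the planar nucleophile and so setting the quaternary (S) centre as aromaticity is lost; the closest known reactions are the Pd-catalysed asymmetric allylic alkylation (Tsuji–Trost) of prochiral enolates and silyl enol ethers to quaternary centres and the γ-selective vinylogous Mukaiyama–Michael additions of 5-methyl-2-silyloxyfurans.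

Step 4
Reactants: 8 (5S)-5-(11-chloro-2-methylideneundecyl)-5-methylfuran-2(5H)-one
Product: 10 (4aS,7aS)-3-(9-chlorononyl)-3-methoxy-4a-methyl-4,4a,7,7a-tetrahydro-3H-furo[3,2-c][1,2]dioxin-6-one (both C3 epimers), via methoxy hydroperoxide 9 (not isolated)
Conditions: O3/O2, CH2Cl2–MeOH (4:1), Sudan Red 7B end point, −78 °C; N2 purge; solvent exchange to CF3CH2OH; Et3N (0.3 equiv), 0 °C → rt
Reagents that add atoms: ozone [O-][O+]=O; methanol CO
Why: ozonolysis (Criegee mechanism) cleaves only the electron-rich 1,1-disubstituted alkene, the primary ozonide fragments mainly to formaldehyde and the ketone O-oxide, which methanol traps as the α-methoxy hydroperoxide, and base-mediated intramolecular peroxy-Michael (oxa-Michael) addition to the butenolide then closes the 1,2-dioxane with C7a necessarily (S) because the tether from the quaternary C4a can only reach the same face (cis fusion).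

Step 5
Reactants: 10 (4aS,7aS)-3-(9-chlorononyl)-3-methoxy-4a-methyl-4,4a,7,7a-tetrahydro-3H-furo[3,2-c][1,2]dioxin-6-one
Product: 11 (3S,4aS,7aS)-3-(9-chlorononyl)-3,4a-dimethyl-4,4a,7,7a-tetrahydro-3H-furo[3,2-c][1,2]dioxin-6-one
Conditions: TiCl4 (2.5 equiv) and Me2Zn (2.5 equiv), CH2Cl2, −78 °C, 15 min; then 10, −78 → −30 °C
Reagents that add atoms: dimethyltitanium dichloride C[Ti](C)(Cl)Cl (formed in the flask from dimethylzinc C[Zn]C and titanium tetrachloride Cl[Ti](Cl)(Cl)Cl)
Why: Proposed new method: the titanium Lewis acid ionises the methoxy group to a cyclic peroxycarbenium ion, so both ketal epimers converge, and methyl is delivered along the axial trajectory of the half-chair in which the C4a–O(lactone) bond is pseudoaxial, that is syn to the lactone oxygen and not syn to the C4a methyl (Me/Me 1,3-diaxial strain avoided), which leaves the chloroalkyl chain equatorial and gives the (3S) centre; the closest known reactions are Reetz SN1 methylation of ketals and tertiary halides with Me2TiCl2 and TiCl4-mediated substitution of cyclic peroxyketals by π-nucleophiles through peroxycarbenium ions.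

Step 6
Reactants: 11 (3S,4aS,7aS)-3-(9-chlorononyl)-3,4a-dimethyl-4,4a,7,7a-tetrahydro-3H-furo[3,2-c][1,2]dioxin-6-one
Product: 12 (3S,4aS,7aS)-3,4a-dimethyl-3-{9-[(1-phenyl-1H-tetrazol-5-yl)sulfanyl]nonyl}-4,4a,7,7a-tetrahydro-3H-furo[3,2-c][1,2]dioxin-6-one
Conditions: sodium 1-phenyl-1H-tetrazole-5-thiolate (1.5 equiv), NaI (0.2 equiv), DMF, 45 °C
Reagents that add atoms: sodium 1-phenyl-1H-tetrazole-5-thiolate [Na+].[S-]c1nnnn1-c1ccccc1
Why: iodide-catalysed SN2 displacement of the primary chloride by the soft, very weakly basic tetrazolethiolate leaves the dialkyl peroxide and the lactone untouched and affects no stereocentre.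

Step 7
Reactants: 12 (3S,4aS,7aS)-3,4a-dimethyl-3-{9-[(1-phenyl-1H-tetrazol-5-yl)sulfanyl]nonyl}-4,4a,7,7a-tetrahydro-3H-furo[3,2-c][1,2]dioxin-6-one
Product: 13 (3S,4aS,7aS)-3,4a-dimethyl-3-{9-[(1-phenyl-1H-tetrazol-5-yl)sulfonyl]nonyl}-4,4a,7,7a-tetrahydro-3H-furo[3,2-c][1,2]dioxin-6-one
Conditions: (NH4)6Mo7O24·4H2O (10 mol%), 30% H2O2 (6 equiv), EtOH, 0 °C → rt
Reagents that add atoms: hydrogen peroxide OO
Why: molybdate-catalysed sulfide oxidation through peroxomolybdate species gives the sulfone, while the dialkyl peroxide and the lactone are inert to this electrophilic oxidant and no stereocentre is touched.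

Step 8
Reactants: 13 (3S,4aS,7aS)-3,4a-dimethyl-3-{9-[(1-phenyl-1H-tetrazol-5-yl)sulfonyl]nonyl}-4,4a,7,7a-tetrahydro-3H-furo[3,2-c][1,2]dioxin-6-one; 14 (2E,4E)-hepta-2,4-dienal
Product: 15 (3S,4aS,7aS)-3-[(9E,11E,13E)-hexadeca-9,11,13-trien-1-yl]-3,4a-dimethyl-4,4a,7,7a-tetrahydro-3H-furo[3,2-c][1,2]dioxin-6-one
Conditions: 14 (1.5 equiv), KHMDS (1.15 equiv, added last), DME, −78 °C → rt; minor 9Z isomer removed on AgNO3–silica
Reagents that add atoms: none
Why: Julia–Kocienski olefination, in which the metalated PT-sulfone adds to the dienal and Smiles rearrangement with anti elimination of SO2 and the tetrazololate gives the new C9'=C10' alkene E-selectively (potassium counter-ion, DME), extending the (E,E)-diene of 14 to the (E,E,E)-triene, while in-situ deprotonation keeps free base away from the β-peroxy lactone and no stereocentre is affected.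

**Compound list**
1 | 2-methylfuran | Cc1ccco1 | starting material
2 | (5-methylfuran-2-yl)lithium | [Li]c1ccc(C)o1 | intermediate
3 | 2-methyl-5-[(trimethylsilyl)oxy]furan | Cc1ccc(O[Si](C)(C)C)o1 | intermediate
4 | 1-bromo-8-chlorooctane | ClCCCCCCCCBr | starting material
5 | 3-chloro-2-(chloromethyl)prop-1-ene | C=C(CCl)CCl | starting material
6 | (8-chlorooctyl)magnesium bromide | ClCCCCCCCC[Mg]Br | intermediate
7 | 11-chloro-2-(chloromethyl)undec-1-ene | C=C(CCl)CCCCCCCCCCl | intermediate
8 | (5S)-5-(11-chloro-2-methylideneundecyl)-5-methylfuran-2(5H)-one | C=C(CCCCCCCCCCl)C[C@]1(C)OC(=O)C=C1 | intermediate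
9 | (5S)-5-(11-chloro-2-hydroperoxy-2-methoxyundecyl)-5-methylfuran-2(5H)-one (both epimers at the ketal carbon) | COC(OO)(CCCCCCCCCCl)C[C@]1(C)OC(=O)C=C1 | intermediate
10 | (4aS,7aS)-3-(9-chlorononyl)-3-methoxy-4a-methyl-4,4a,7,7a-tetrahydro-3H-furo[3,2-c][1,2]dioxin-6-one (both C3 epimers) | COC1(CCCCCCCCCCl)C[C@]2(C)OC(=O)C[C@@H]2OO1 | intermediate
11 | (3S,4aS,7aS)-3-(9-chlorononyl)-3,4a-dimethyl-4,4a,7,7a-tetrahydro-3H-furo[3,2-c][1,2]dioxin-6-one | ClCCCCCCCCC[C@@]1(C)C[C@]2(C)OC(=O)C[C@@H]2OO1 | intermediate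
12 | (3S,4aS,7aS)-3,4a-dimethyl-3-{9-[(1-phenyl-1H-tetrazol-5-yl)sulfanyl]nonyl}-4,4a,7,7a-tetrahydro-3H-furo[3,2-c][1,2]dioxin-6-one | c1ccccc1-n1nnnc1SCCCCCCCCC[C@@]1(C)C[C@]2(C)OC(=O)C[C@@H]2OO1 | intermediate
13 | (3S,4aS,7aS)-3,4a-dimethyl-3-{9-[(1-phenyl-1H-tetrazol-5-yl)sulfonyl]nonyl}-4,4a,7,7a-tetrahydro-3H-furo[3,2-c][1,2]dioxin-6-one | c1ccccc1-n1nnnc1S(=O)(=O)CCCCCCCCC[C@@]1(C)C[C@]2(C)OC(=O)C[C@@H]2OO1 | intermediate
14 | (2E,4E)-hepta-2,4-dienal | CC/C=C/C=C/C=O | starting material
15 | (3S,4aS,7aS)-3-[(9E,11E,13E)-hexadeca-9,11,13-trien-1-yl]-3,4a-dimethyl-4,4a,7,7a-tetrahydro-3H-furo[3,2-c][1,2]dioxin-6-one | CC/C=C/C=C/C=C/CCCCCCCC[C@@]1(C)C[C@]2(C)OC(=O)C[C@@H]2OO1 | target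

**Step count and risks**

Total step count: 8. Longest linear sequence: 7 steps (steps 2–8 from 4 and 5; equally steps 1 and 3–8 from 1).

Steps most likely to fail:

Step 3. Risks are α- instead of γ-allylation of the furanolate, and insufficient enantioselectivity at a quaternary centre. The fallback sets out from 1 and 7 and comes back at 8. Sensitised photooxygenation of 1 (O2, rose bengal, hν, i-Pr2NEt, CH2Cl2) dearomatises the furan to 5-hydroxy-5-methylfuran-2(5H)-one F1, the ring tautomer of (Z)-4-oxopent-2-enoic acid. Indium-mediated Barbier allylation of its keto form with 7 (In, NaI, THF/H2O), followed by spontaneous lactonisation, gives racemic 5-(11-chloro-2-methylideneundecyl)-5-methylfuran-2(5H)-one F2. Preparative chiral SFC then delivers 8. This replaces catalyst control by resolution.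

Step 5. Risks are Lewis-acid fragmentation of the peroxyketal (O–O heterolysis or proton loss) and a wrong or low facial preference. The fallback sets out from 8 and comes back at 11. Mukaiyama–Isayama hydroperoxysilylation (Co(thd)2 cat., O2, Et3SiH, 1,2-dichloroethane) gives (5S)-5-{11-chloro-2-methyl-2-[(triethylsilyl)peroxy]undecyl}-5-methylfuran-2(5H)-one F3 as a 1:1 mixture at the new centre. TBAF/AcOH (THF, 0 °C) liberates (5S)-5-(11-chloro-2-hydroperoxy-2-methylundecyl)-5-methylfuran-2(5H)-one F4, which closes with Et3N in CF3CH2OH by peroxy-Michael addition. This gives 11 together with its epimer (3R,4aS,7aS)-3-(9-chlorononyl)-3,4a-dimethyl-4,4a,7,7a-tetrahydro-3H-furo[3,2-c][1,2]dioxin-6-one F5, separated by chromatography. Radical O2 trapping replaces the cationic methylation, at the price of no control at C3.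

Step 8. Risks are enolisation and retro-Michael opening of the β-peroxy lactone by the amide base, and incomplete E-selectivity with a conjugated aldehyde. The fallback sets out from 11 (and 14) and comes back at 15.
- Finkelstein exchange (NaI, acetone, 50 °C) gives (3S,4aS,7aS)-3-(9-iodononyl)-3,4a-dimethyl-4,4a,7,7a-tetrahydro-3H-furo[3,2-c][1,2]dioxin-6-one F6.
- Trimethylamine N-oxide in DMSO at rt oxidises it to 9-[(3S,4aS,7aS)-3,4a-dimethyl-6-oxohexahydro-3H-furo[3,2-c][1,2]dioxin-3-yl]nonanal F7.
- Separately, 14 is reduced (NaBH4, CeCl3, MeOH) to (2E,4E)-hepta-2,4-dien-1-ol F8, which with Bu3P·HBr gives tributyl[(2E,4E)-hepta-2,4-dien-1-yl]phosphonium bromide F9.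
- LiHMDS (THF, −78 °C) converts it to tributyl[(2E,4E)-hepta-2,4-dien-1-ylidene]phosphorane F10, which condenses with F7 in an E-selective allylic trialkylphosphonium Wittig reaction to give 15.

The weakly basic ylide replaces the sulfone anion and the amide base.

**Further compounds**
F1 | step 3 | 5-hydroxy-5-methylfuran-2(5H)-one | CC1(O)OC(=O)C=C1
F2 | step 3 | racemic 5-(11-chloro-2-methylideneundecyl)-5-methylfuran-2(5H)-one | C=C(CCCCCCCCCCl)CC1(C)OC(=O)C=C1
F3 | step 5 | (5S)-5-{11-chloro-2-methyl-2-[(triethylsilyl)peroxy]undecyl}-5-methylfuran-2(5H)-one (1:1 epimers) | CC(OO[Si](CC)(CC)CC)(CCCCCCCCCCl)C[C@]1(C)OC(=O)C=C1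
F4 | step 5 | (5S)-5-(11-chloro-2-hydroperoxy-2-methylundecyl)-5-methylfuran-2(5H)-one (1:1 epimers) | CC(OO)(CCCCCCCCCCl)C[C@]1(C)OC(=O)C=C1
F5 | step 5 | (3R,4aS,7aS)-3-(9-chlorononyl)-3,4a-dimethyl-4,4a,7,7a-tetrahydro-3H-furo[3,2-c][1,2]dioxin-6-one | ClCCCCCCCCC[C@]1(C)C[C@]2(C)OC(=O)C[C@@H]2OO1
F6 | step 8 | (3S,4aS,7aS)-3-(9-iodononyl)-3,4a-dimethyl-4,4a,7,7a-tetrahydro-3H-furo[3,2-c][1,2]dioxin-6-one | ICCCCCCCCC[C@@]1(C)C[C@]2(C)OC(=O)C[C@@H]2OO1
F7 | step 8 | 9-[(3S,4aS,7aS)-3,4a-dimethyl-6-oxohexahydro-3H-furo[3,2-c][1,2]dioxin-3-yl]nonanal | O=CCCCCCCCC[C@@]1(C)C[C@]2(C)OC(=O)C[C@@H]2OO1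
F8 | step 8 | (2E,4E)-hepta-2,4-dien-1-ol | CC/C=C/C=C/CO
F9 | step 8 | tributyl[(2E,4E)-hepta-2,4-dien-1-yl]phosphonium bromide | CC/C=C/C=C/C[P+](CCCC)(CCCC)CCCC.[Br-]
F10 | step 8 | tributyl[(2E,4E)-hepta-2,4-dien-1-ylidene]phosphorane | CC/C=C/C=C/C=P(CCCC)(CCCC)CCCC
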